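**Plan**
- Retrosynthesis: the ring A O–H is traced back to O–CH3. Ring A is then opened at C2–C3 and C1–C6 (cycloaddition, silanol loss and CO2 loss read backwards) to 3,5-dibromo-2-pyrone and the O-silyl ketene acetal of an aryl methoxyacetate. The ester C–O bond, the ring B O–CH3 bond, the ring B–O–ring C bond and the three ring B C–Br bonds are then cut back to guaiacol.
- Enabling feature: in ring A (C1 OH, C2 OAr, C3 Br, C4 H, C5 Br, C6 H) the run C3(Br)–C4(H)–C5(Br)–C6(H) is the C3–C6 diene of 3,5-dibromo-2-pyrone. The neighbouring oxygen-bearing carbons C1 and C2 are the two carbons of a ketene acetal, with C2 as the acetal carbon that already carries the ring B oxygen.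
- Forward order: ring B comes from guaiacol by tribromination. Ring C is attached with a symmetrical diaryliodonium salt assembled from 2,4-dibromo-1-iodobenzene and 1,3-dibromobenzene. The freed ring B oxygen is acylated and the ester is converted to the ketene acetal. Ring A is built last on that oxygen by [4+2] cycloaddition, aromatization and CO2 loss, and demethylation ends the route.
- Stereochemistry: the target is achiral; the sp3 centres of the bridged intermediates are transient and vanish on aromatization.

Key step: step 8

Remark on the chemistry: soft enolization is assumed to give mainly the Z ketene acetal 12 (methoxy cis to silyloxy). The E isomer and both endo and exo modes of addition lead to the same arene, so 15 is written without configuration (racemic, mixture of diastereomers).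

Step 1
Reactants: 1 guaiacol
Product: 2 4,5,6-tribromo-2-methoxyphenol
Conditions: Br2 (3.1 equiv), AcOH, 0 → 40 °C
Reagents that add atoms: bromine, BrBr
Why: Electrophilic aromatic bromination in which the hydroxyl group directs the first two bromines para and ortho to itself (C4, C6) and the methoxy group directs the third para to itself (C5), the pattern that exhaustive halogenation of guaiacol follows.

Step 2
Reactants: 3 2,4-dibromo-1-iodobenzene; 4 1,3-dibromobenzene
Product: 7 bis(2,4-dibromophenyl)iodonium chloride, via bis(sulfooxy)iodoarene 5 (not isolated), via iodonium hydrogen sulfate 6 (not isolated)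
Conditions: 3, K2S2O8 (1.3 equiv), conc. H2SO4, 0 → 23 °C; then 4 (1.1 equiv), 23 °C; ice, aq. NaCl
Reagents that add atoms: potassium peroxodisulfate, [K+].[K+].[O-]S(=O)(=O)OOS(=O)(=O)[O-]; sodium chloride, [Na+].[Cl-]
Why: Peroxodisulfate in sulfuric acid oxidizes the aryl iodide to the trivalent iodine bis(hydrogen sulfate) 5, a strong electrophile that substitutes 1,3-dibromobenzene at C4 (para to one bromine, ortho to the other) by electrophilic aromatic substitution, the classical acid-mediated diaryliodonium synthesis for deactivated arenes; anion exchange then precipitates the sparingly soluble chloride.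

Step 3
Reactants: 2 4,5,6-tribromo-2-methoxyphenol; 7 bis(2,4-dibromophenyl)iodonium chloride
Product: 8 1,2,3-tribromo-4-(2,4-dibromophenoxy)-5-methoxybenzene
Conditions: NaOH (1.1 equiv), H2O–1,4-dioxane, 80–100 °C
Reagents that add atoms: none
Why: Metal-free O-arylation of a phenoxide with a diaryliodonium salt (ligand exchange at trivalent iodine, then ligand coupling), the standard entry to ortho-substituted polybrominated diphenyl ethers; the symmetrical salt leaves no choice of aryl group, no copper or palladium meets the C–Br bonds, and the aryl iodide released is compound 3, which can be returned to step 2.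

Step 4
Reactants: 8 1,2,3-tribromo-4-(2,4-dibromophenoxy)-5-methoxybenzene
Product: 9 3,4,5-tribromo-2-(2,4-dibromophenoxy)phenol
Conditions: BBr3 (1.5 equiv), CH2Cl2, −78 → 23 °C; H2O
Reagents that add atoms: none
Why: Lewis acid demethylation of an aryl methyl ether (boron coordinates to oxygen, bromide attacks the methyl group by SN2), which leaves diaryl ethers and aryl bromides untouched.

Step 5
Reactants: 9 3,4,5-tribromo-2-(2,4-dibromophenoxy)phenol; 10 methoxyacetyl chloride
Product: 11 3,4,5-tribromo-2-(2,4-dibromophenoxy)phenyl methoxyacetate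
Conditions: pyridine (2 equiv), DMAP (cat.), CH2Cl2, 0 → 23 °C
Reagents that add atoms: none
Why: Acylation of a phenol by an acid chloride under nucleophilic catalysis, which is easy at this oxygen (one ortho substituent only) and installs as an ester oxygen what becomes the hindered diaryl ether oxygen.

Step 6
Reactants: 11 3,4,5-tribromo-2-(2,4-dibromophenoxy)phenyl methoxyacetate
Product: 12 (Z)-1-(tert-butyldimethylsilyloxy)-2-methoxy-1-[3,4,5-tribromo-2-(2,4-dibromophenoxy)phenoxy]ethene
Conditions: t-BuMe2SiOTf (1.3 equiv), Et3N (2 equiv), CH2Cl2, 0 → 23 °C; evaporate, extract into dry hexane–toluene, filter, concentrate; used crude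
Reagents that add atoms: tert-butyldimethylsilyl trifluoromethanesulfonate, CC(C)(C)[Si](C)(C)OS(=O)(=O)C(F)(F)F
Why: Soft enolization (O-silylation of the ester carbonyl by the silyl triflate, then deprotonation by the amine) gives the silyl ketene acetal without a free enolate, which could otherwise expel the aryloxide with formation of methoxyketene.

Step 7
Reactants: 13 coumalic acid
Product: 14 3,5-dibromo-2H-pyran-2-one
Conditions: NBS (2.5 equiv), LiOAc (cat.), MeCN–H2O, 23 °C
Reagents that add atoms: N-bromosuccinimide, BrN1C(=O)CCC1=O
Why: Bromodecarboxylation at C5 together with electrophilic bromination at C3 of the pyrone, the known one-step preparation of this dibromopyrone from coumalic acid.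

Step 8
Reactants: 12 (Z)-1-(tert-butyldimethylsilyloxy)-2-methoxy-1-[3,4,5-tribromo-2-(2,4-dibromophenoxy)phenoxy]ethene; 14 3,5-dibromo-2H-pyran-2-one
Product: 17 bromoiesol A methyl ether, via bridged lactone 15 (not isolated), via dienyl lactone 16 (not isolated)
Conditions: CH2Cl2, 23–40 °C; then Me3SiOTf (0.2 equiv), −78 → 23 °C
Reagents that add atoms: none
Why: Proposed new method: the nucleophilic CH(OMe) carbon of the ketene acetal bonds to the electrophilic C6 of the dibromopyrone and the acetal carbon to C3 (asynchronous inverse-electron-demand Diels–Alder reaction), the bridged lactone 15 is then ionized at its silyl ketal and loses the neighbouring proton, and the bicyclic diene 16 expels CO2 by retro-[4+2] cycloaddition; the closest known reaction type is the cycloaddition of 2-pyrones with ketene acetals that gives aryl ethers after loss of CO2 and an alcohol, which has not been shown for an O-aryl O-silyl ketene acetal that must keep its aryloxy group. Ring A closes by this intermolecular [4+2] cycloaddition, which forms its C1–C6 and C2–C3 bonds together. The sp3 centres of 15 and 16 are transient and racemic and none reaches the product, so no stereocontrol is called for. Regiochemistry follows the polarization of both partners and is the sense in which enol ethers add to 3-bromo- and 3,5-dibromo-2-pyrone (oxygen-bearing carbon next to C3–Br). The selectivity that decides the step is which ketal oxygen leaves: aryloxide is the better nucleofuge on thermolysis, so the ketal is not heated but opened at low temperature at the bridged-lactone stage, where unassisted heterolysis is slow (the cation is not allylic and lies between C–Br and C–OMe), by a silyl triflate that silylates or, once triflic acid is released, protonates the more basic silyl ether oxygen and not the oxygen of the pentabrominated aryloxy group. The bulky tert-butyldimethylsilyl group and the non-nucleophilic triflate counter-ion disfavour attack at silicon, which would unmask a hemiketal and eject the phenoxide.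

Step 9
Reactants: 17 bromoiesol A methyl ether
Product: 18 bromoiesol A
Conditions: BBr3 (2 equiv), CH2Cl2, −78 → 23 °C; H2O
Reagents that add atoms: none
Why: BBr3 demethylation of the ring A anisole, the usual conversion of methoxylated polybrominated diphenyl ethers into their phenols, with the diaryl ether links and all seven C–Br bonds inert.

**Compound list**
1 | guaiacol (2-methoxyphenol) | COc1ccccc1O | starting material
2 | 4,5,6-tribromo-2-methoxyphenol | COc1cc(Br)c(Br)c(Br)c1O | intermediate
3 | 2,4-dibromo-1-iodobenzene | Brc1ccc(I)c(Br)c1 | starting material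
4 | 1,3-dibromobenzene | Brc1cccc(Br)c1 | starting material
5 | 1-[bis(sulfooxy)iodo]-2,4-dibromobenzene (trivalent iodine bis(hydrogen sulfate) of 3) | OS(=O)(=O)OI(OS(=O)(=O)O)c1ccc(Br)cc1Br | intermediate (not isolated)
6 | bis(2,4-dibromophenyl)iodonium hydrogen sulfate | Brc1ccc([I+]c2ccc(Br)cc2Br)c(Br)c1.OS(=O)(=O)[O-] | intermediate (not isolated)
7 | bis(2,4-dibromophenyl)iodonium chloride | Brc1ccc([I+]c2ccc(Br)cc2Br)c(Br)c1.[Cl-] | intermediate
8 | 1,2,3-tribromo-4-(2,4-dibromophenoxy)-5-methoxybenzene | COc1cc(Br)c(Br)c(Br)c1Oc1ccc(Br)cc1Br | intermediate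
9 | 3,4,5-tribromo-2-(2,4-dibromophenoxy)phenol | Oc1cc(Br)c(Br)c(Br)c1Oc1ccc(Br)cc1Br | intermediate
10 | methoxyacetyl chloride | COCC(=O)Cl | starting material
11 | 3,4,5-tribromo-2-(2,4-dibromophenoxy)phenyl methoxyacetate | COCC(=O)Oc1cc(Br)c(Br)c(Br)c1Oc1ccc(Br)cc1Br | intermediate
12 | (Z)-1-(tert-butyldimethylsilyloxy)-2-methoxy-1-[3,4,5-tribromo-2-(2,4-dibromophenoxy)phenoxy]ethene | CO/C=C(\O[Si](C)(C)C(C)(C)C)Oc1cc(Br)c(Br)c(Br)c1Oc1ccc(Br)cc1Br | intermediate
13 | coumalic acid (2-oxo-2H-pyran-5-carboxylic acid) | O=C1C=CC(C(=O)O)=CO1 | starting material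
14 | 3,5-dibromo-2H-pyran-2-one | O=C1OC=C(Br)C=C1Br | intermediate
15 | 4,7-dibromo-5-(tert-butyldimethylsilyloxy)-6-methoxy-5-[3,4,5-tribromo-2-(2,4-dibromophenoxy)phenoxy]-2-oxabicyclo[2.2.2]oct-7-en-3-one (racemic, mixture of diastereomers, configuration not specified) | O=C1OC2C(OC)C(O[Si](C)(C)C(C)(C)C)(Oc3cc(Br)c(Br)c(Br)c3Oc3ccc(Br)cc3Br)C1(Br)C=C2Br | intermediate (not isolated)
16 | 4,7-dibromo-6-methoxy-5-[3,4,5-tribromo-2-(2,4-dibromophenoxy)phenoxy]-2-oxabicyclo[2.2.2]octa-5,7-dien-3-one (racemic, configuration not specified) | O=C1OC2C(OC)=C(Oc3cc(Br)c(Br)c(Br)c3Oc3ccc(Br)cc3Br)C1(Br)C=C2Br | intermediate (not isolated)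
17 | bromoiesol A methyl ether, 1,2,3-tribromo-5-(2,4-dibromo-6-methoxyphenoxy)-4-(2,4-dibromophenoxy)benzene | COc1cc(Br)cc(Br)c1Oc1cc(Br)c(Br)c(Br)c1Oc1ccc(Br)cc1Br | intermediate
18 | bromoiesol A, 3,5-dibromo-2-[3,4,5-tribromo-2-(2,4-dibromophenoxy)phenoxy]phenol | Oc1cc(Br)cc(Br)c1Oc1cc(Br)c(Br)c(Br)c1Oc1ccc(Br)cc1Br | target

**Step count**
Total steps: 9. Longest linear sequence: 7 steps (steps 1, 3, 4, 5, 6, 8, 9 from guaiacol); steps 2 and 7 prepare the two partners.

**Steps most likely to fail**

1. Step 8. The ketal carbon may shed the aryloxide instead of the silyloxy group, either pushed out by the silyloxy lone pair or after cleavage of the O–Si bond. Ring A would then aromatize without the diaryl ether link and rings B and C would be released as the phenol. The first C–C bond may also form without ring closure at C3, leaving an open conjugate adduct.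
 Fallback (known chemistry; sets out from 9, returns at 17): ring A is delivered as an iodonium electrophile. Commercial 2,4-dibromo-6-methoxyaniline (COc1cc(Br)cc(Br)c1N) is diazotized (NaNO2, H2SO4, 0 °C) to 2,4-dibromo-6-methoxybenzenediazonium hydrogen sulfate F1. Treatment with KI gives 1,5-dibromo-2-iodo-3-methoxybenzene F2 (Sandmeyer-type iodination). Oxidation with mCPBA and TsOH·H2O in MeCN, then capture by 1,3,5-trimethoxybenzene, gives (2,4-dibromo-6-methoxyphenyl)(2,4,6-trimethoxyphenyl)iodonium 4-methylbenzenesulfonate F3. The potassium phenoxide of 9 (KOt-Bu, THF, 40 °C) is arylated by F3, the electron-rich trimethoxyphenyl group staying on iodine, to give 17; step 9 follows.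

2. Step 6. The enolizing active ester may lose its aryloxide with formation of methoxyketene, silylation may occur at carbon, or the ketene acetal may hydrolyse during isolation.
 Fallback (sets out from 11, returns at 16): the ketene acetal is no longer prepared and handled as a separate compound. Ester 11 is enolized in the presence of pyrone 14 with Me3SiOTf (2.5 equiv) and i-Pr2NEt in CH2Cl2 at −78 → 0 °C (one-flask enol silane formation and Mukaiyama–Michael addition). The transient (Z)-2-methoxy-1-[3,4,5-tribromo-2-(2,4-dibromophenoxy)phenoxy]-1-(trimethylsilyloxy)ethene F4 adds to C6 of the silyl-activated pyrone as it forms, and the ring closes at C3 to the trimethylsilyl bridged lactone F5. The excess silyl triflate opens the ketal of F5 with loss of hexamethyldisiloxane to 16, which gives 17 as in step 8.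

3. Step 3. Ligand coupling of the hindered, weakly nucleophilic 2,6-disubstituted phenoxide may be slow, so that hydrolysis of the iodonium salt or aryl transfer to chloride or hydroxide consumes the reagent.
 Fallback (sets out from 2, returns at 8): the ether bond is made by SNAr and the second ring C bromine is installed afterwards. Phenol 2 (K2CO3, DMF, 80 °C) displaces fluoride from commercial 3-bromo-4-fluoronitrobenzene to give 1,2,3-tribromo-4-(2-bromo-4-nitrophenoxy)-5-methoxybenzene F6. Reduction with Fe powder and NH4Cl in EtOH–H2O (no hydrogenolysis conditions, so the C–Br bonds stay) gives 3-bromo-4-(2,3,4-tribromo-6-methoxyphenoxy)aniline F7. Diazotization with t-BuONO in MeCN gives 3-bromo-4-(2,3,4-tribromo-6-methoxyphenoxy)benzenediazonium bromide F8, which CuBr2 converts (Sandmeyer bromination) into 8.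

**Further compounds**
F1 | step 8 | 2,4-dibromo-6-methoxybenzenediazonium hydrogen sulfate | COc1cc(Br)cc(Br)c1[N+]#N.OS(=O)(=O)[O-]
F2 | step 8 | 1,5-dibromo-2-iodo-3-methoxybenzene | COc1cc(Br)cc(Br)c1I
F3 | step 8 | (2,4-dibromo-6-methoxyphenyl)(2,4,6-trimethoxyphenyl)iodonium 4-methylbenzenesulfonate | COc1cc(Br)cc(Br)c1[I+]c1c(OC)cc(OC)cc1OC.Cc1ccc(cc1)S(=O)(=O)[O-]
F4 | step 6 | (Z)-2-methoxy-1-[3,4,5-tribromo-2-(2,4-dibromophenoxy)phenoxy]-1-(trimethylsilyloxy)ethene | CO/C=C(\O[Si](C)(C)C)Oc1cc(Br)c(Br)c(Br)c1Oc1ccc(Br)cc1Br
F5 | step 6 | 4,7-dibromo-6-methoxy-5-[3,4,5-tribromo-2-(2,4-dibromophenoxy)phenoxy]-5-(trimethylsilyloxy)-2-oxabicyclo[2.2.2]oct-7-en-3-one (racemic, configuration not specified) | O=C1OC2C(OC)C(O[Si](C)(C)C)(Oc3cc(Br)c(Br)c(Br)c3Oc3ccc(Br)cc3Br)C1(Br)C=C2Br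
F6 | step 3 | 1,2,3-tribromo-4-(2-bromo-4-nitrophenoxy)-5-methoxybenzene | COc1cc(Br)c(Br)c(Br)c1Oc1ccc(cc1Br)[N+](=O)[O-]
F7 | step 3 | 3-bromo-4-(2,3,4-tribromo-6-methoxyphenoxy)aniline | COc1cc(Br)c(Br)c(Br)c1Oc1ccc(N)cc1Br
F8 | step 3 | 3-bromo-4-(2,3,4-tribromo-6-methoxyphenoxy)benzenediazonium bromide | COc1cc(Br)c(Br)c(Br)c1Oc1ccc(cc1Br)[N+]#N.[Br-]
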